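## Retrosynthetic overview

1. Daphnodorin C 22 ⇐ penta-O-benzyl ether 21 (hydrogenolysis last). 21 ⇐ its flat isomer 19, a seven-membered cyclic enol acetal, by a chiral-acid-catalysed 1,3 O→C shift (Petasis–Ferrier-type ring contraction 7→5). This shift forms the bond between the spiro carbon and the neighbouring ArCH–O carbon.
2. Enabling feature: O=C-3–C-2(spiro)–CH(Ar)–O, spanning the benzofuranone and dihydrofuran rings, is an aldol (β-aryloxy ketone) array. C-2 is the α-carbon of a benzofuran-3(2H)-one whose enol is an aromatic 3-hydroxybenzofuran. The CH carbon lies between the dihydrofuran ring oxygen and a p-oxygenated phenyl ring, so it is a doubly stabilised cation.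
3. One operation should give the C–C bond, the quaternary spiro centre, the adjacent centre, the dihydrofuran ring and the ketone. It should also funnel both acetal epimers into one configuration.
4. 19 ⇐ 2-arylbenzofuranone 16 + ArCHCl2 18. 16 ⇐ Negishi union of 8-bromoflavan 9 with 3-(MOMO)benzofuran 12 (chroman C-8–benzofuran C-2 bond). 9 ⇐ chalcone 5 (asymmetric transfer hydrogenation, Mitsunobu).
5. Ring order: chroman (step 5) → benzofuran brought in ready-made (step 9) → temporary dioxepine (step 12) → dihydrofuran with spiro centre (step 13).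

Key step: step 13

Assumption: the sense of induction of the chiral acid in step 13 cannot be derived from a close model, so a first run would settle the choice of enantiomer (the remote chroman centre should make both pairings similar).

## Route

Step 1
Reactants: 1 2,4,6-trihydroxybenzaldehyde
Product: 2 2,6-dihydroxy-4-(methoxymethoxy)benzaldehyde
Conditions: MOMCl (1.0 equiv), K2CO3, acetone, 0 °C → rt
Reagents that add atoms: chloromethyl methyl ether, COCCl
Why: Williamson-type O-alkylation in which the 4-OH, the only hydroxyl not hydrogen-bonded to the aldehyde and the most acidic one, should take the single equivalent of MOMCl.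

Step 2
Reactants: 2 2,6-dihydroxy-4-(methoxymethoxy)benzaldehyde
Product: 3 2-(benzyloxy)-6-hydroxy-4-(methoxymethoxy)benzaldehyde
Conditions: BnBr (1.05 equiv), K2CO3, DMF, rt
Reagents that add atoms: benzyl bromide, BrCc1ccccc1
Why: Williamson etherification of one of two equivalent hydroxyls, after which the last one is held in a strong chelate to the aldehyde and reacts much more slowly, so the reaction should stop at the monoether.

Step 3
Reactants: 3 2-(benzyloxy)-6-hydroxy-4-(methoxymethoxy)benzaldehyde; 4 1-[4-(benzyloxy)phenyl]ethanone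
Product: 5 (E)-3-[2-(benzyloxy)-6-hydroxy-4-(methoxymethoxy)phenyl]-1-[4-(benzyloxy)phenyl]prop-2-en-1-one
Conditions: KOH, EtOH, rt → 40 °C
Reagents that add atoms: none
Why: Claisen–Schmidt condensation in which only the ketone can enolise and only the aldehyde can accept, dehydration gives the conjugated E-enone, and MOM and benzyl ethers are stable to base.

Step 4
Reactants: 5 (E)-3-[2-(benzyloxy)-6-hydroxy-4-(methoxymethoxy)phenyl]-1-[4-(benzyloxy)phenyl]prop-2-en-1-one
Product: 7 (1R)-3-[2-(benzyloxy)-6-hydroxy-4-(methoxymethoxy)phenyl]-1-[4-(benzyloxy)phenyl]propan-1-ol, via 3-[2-(benzyloxy)-6-hydroxy-4-(methoxymethoxy)phenyl]-1-[4-(benzyloxy)phenyl]propan-1-one 6 (not isolated)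
Conditions: RuCl[(R,R)-TsDPEN](p-cymene) (2 mol %), HCO2Na, MeOH/H2O, 40 °C
Reagents that add atoms: none
Why: Noyori–Ikariya asymmetric transfer hydrogenation run as the known one-pot C=C/C=O reduction of chalcones, in which the Ru hydride first reduces the enone 1,4 to ketone 6 and then adds to one face of the aryl ketone, the (R,R)-ligand giving the (R)-benzylic alcohol through the usual CH/π-organised six-membered transition state.

Step 5
Reactants: 7 (1R)-3-[2-(benzyloxy)-6-hydroxy-4-(methoxymethoxy)phenyl]-1-[4-(benzyloxy)phenyl]propan-1-ol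
Product: 8 (2S)-5-(benzyloxy)-2-[4-(benzyloxy)phenyl]-7-(methoxymethoxy)chromane
Conditions: PPh3, DIAD, toluene/THF, −10 → 0 °C
Reagents that add atoms: none
Why: Intramolecular Mitsunobu etherification (6-exo-tet) in which the phenol displaces the activated benzylic oxygen with inversion, (R)-carbinol to (2S)-chroman, while low temperature and a weakly polar medium hold back ionisation of the p-alkoxybenzylic centre.

Step 6
Reactants: 8 (2S)-5-(benzyloxy)-2-[4-(benzyloxy)phenyl]-7-(methoxymethoxy)chromane
Product: 9 (2S)-5-(benzyloxy)-2-[4-(benzyloxy)phenyl]-8-bromo-7-(methoxymethoxy)chromane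
Conditions: NBS (1.0 equiv), CH2Cl2, −78 → −20 °C
Reagents that add atoms: N-bromosuccinimide, O=C1CCC(=O)N1Br
Why: Electrophilic aromatic bromination of by far the most electron-rich ring, where C-8, next to the tied-back ring oxygen, is attacked in preference to C-6 between two freely rotating alkoxy groups, as is usual for 5,7-dialkoxyflavans.

Step 7
Reactants: 10 4,6-dihydroxy-1-benzofuran-3(2H)-one
Product: 11 4,6-bis(benzyloxy)-1-benzofuran-3(2H)-one
Conditions: BnBr (2.2 equiv), K2CO3, DMF, rt
Reagents that add atoms: benzyl bromide, BrCc1ccccc1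
Why: Williamson etherification of both phenols with a weak base that deprotonates the phenols far more than C-2, so O-alkylation should prevail over C-2 alkylation.

Step 8
Reactants: 11 4,6-bis(benzyloxy)-1-benzofuran-3(2H)-one
Product: 12 4,6-bis(benzyloxy)-3-(methoxymethoxy)-1-benzofuran
Conditions: KHMDS, THF, −78 °C; MOMCl, −78 → 0 °C
Reagents that add atoms: chloromethyl methyl ether, COCCl
Why: O-alkylation of a potassium enolate by a hard α-chloro ether, which takes enolates at oxygen and is helped here by the aromaticity of the 3-alkoxybenzofuran formed.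

Step 9
Reactants: 12 4,6-bis(benzyloxy)-3-(methoxymethoxy)-1-benzofuran; 9 (2S)-5-(benzyloxy)-2-[4-(benzyloxy)phenyl]-8-bromo-7-(methoxymethoxy)chromane
Product: 15 (2S)-5-(benzyloxy)-2-[4-(benzyloxy)phenyl]-8-[4,6-bis(benzyloxy)-3-(methoxymethoxy)-1-benzofuran-2-yl]-7-(methoxymethoxy)chromane, via [4,6-bis(benzyloxy)-3-(methoxymethoxy)-1-benzofuran-2-yl]lithium 13 (not isolated), via [4,6-bis(benzyloxy)-3-(methoxymethoxy)-1-benzofuran-2-yl]zinc chloride 14 (not isolated)
Conditions: 12, n-BuLi, THF, −78 °C; ZnCl2, → rt; 9, Pd2(dba)3 (2.5 mol %), SPhos (10 mol %), THF, 65 °C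
Reagents that add atoms: none
Why: C-2 lithiation of the benzofuran (most acidic C–H, assisted by O-1 and the 3-OMOM group), transmetalation and Negishi coupling with a dialkylbiarylphosphine ligand of the kind used for tri-ortho-substituted (hetero)biaryls, with no stereocentre touched.

Step 10
Reactants: 15 (2S)-5-(benzyloxy)-2-[4-(benzyloxy)phenyl]-8-[4,6-bis(benzyloxy)-3-(methoxymethoxy)-1-benzofuran-2-yl]-7-(methoxymethoxy)chromane
Product: 16 4,6-bis(benzyloxy)-2-{(2S)-5-(benzyloxy)-2-[4-(benzyloxy)phenyl]-7-hydroxychroman-8-yl}-1-benzofuran-3(2H)-one (both epimers at benzofuranone C-2)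
Conditions: HCl (cat.), MeOH/THF, 0 °C → rt, argon
Reagents that add atoms: none
Why: Acid-catalysed acetal methanolysis frees the phenol and the enol (which settles as the ketone) while benzyl ethers and the chroman C-2–O bond survive, excess methanol binds the formaldehyde unit as dimethoxymethane, and mild acid with exclusion of air holds back cyclodehydration onto C-3 and autoxidation at the labile C-2.

Step 11
Reactants: 17 4-(benzyloxy)benzaldehyde
Product: 18 1-(benzyloxy)-4-(dichloromethyl)benzene
Conditions: SOCl2, DMF (cat.), CH2Cl2, 0 °C → rt; used crude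
Reagents that add atoms: thionyl chloride, O=S(Cl)Cl
Why: Deoxygenative gem-dichlorination of an aromatic aldehyde under Vilsmeier-type activation, a known conversion that is favoured by the p-alkoxy group and leaves the benzyl ether intact.

Step 12
Reactants: 16 4,6-bis(benzyloxy)-2-{(2S)-5-(benzyloxy)-2-[4-(benzyloxy)phenyl]-7-hydroxychroman-8-yl}-1-benzofuran-3(2H)-one; 18 1-(benzyloxy)-4-(dichloromethyl)benzene
Product: 19 cyclic 4-(benzyloxy)benzylidene acetal of the enol form of 16 (1,3-dioxepine ring made of the acetal CH, O on chroman C-7, C-7, C-8, benzofuran C-2, C-3 and O on C-3; chroman C-2 S; both acetal epimers)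
Conditions: Cs2CO3, DMF (degassed, dilute), 0 °C → rt, argon; basic alumina
Reagents that add atoms: none
Why: Double Williamson-type O-alkylation with a gem-dihalide, the way catechols and 2,2'-biaryldiols are bridged to cyclic acetals, in which the ionising hard electrophile should take the enolate at oxygen as MOMCl does in step 8, the acetal is inert to base and cannot rearrange here, and its new stereocentre forms unselectively but is erased in step 13.

Step 13
Reactants: 19 cyclic 4-(benzyloxy)benzylidene acetal of the enol form of 16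
Product: 21 (2S,2'S,8'S)-4,5',6-tris(benzyloxy)-2',8'-bis[4-(benzyloxy)phenyl]-3',4'-dihydro-2'H,8'H-spiro[1-benzofuran-2,9'-furo[2,3-h]chromen]-3-one (penta-O-benzyldaphnodorin C), via ring-opened oxocarbenium ion 20 (not isolated)
Conditions: TRIP (10 mol %, whichever enantiomer leads to the 2S spiro centre), 4 Å MS, toluene, −20 °C → rt
Reagents that add atoms: none
Why: Proposed new method: the chiral phosphoric acid protonates the enol-side acetal oxygen (an acetal with an aryl-type leaving group and a p-alkoxybenzyl-stabilised cation is the classical case of general-acid catalysis), the dioxepine opens to ion 20, in which an aromatic 3-hydroxybenzofuran is tethered to an aryloxycarbenium ion on chroman O-7 and paired with the chiral phosphate, and C-2 of the enol attacks the cationic carbon while the enol proton returns to the phosphate, a net 1,3 O→C shift that contracts the ring and unveils the C-3 ketone. The closest known reaction types are the Lewis-acid Petasis–Ferrier rearrangement of cyclic enol acetals and its chiral-phosphoric-acid-catalysed aza variant of hemiaminal vinyl ethers. The one ring closed, the dihydrofuran, closes in a 5-(enol-exo) mode that is 5-endo-trig for the O=C+ form but 5-exo-trig for the dominant p-quinoid benzyl-cation form, like the enol-to-oxocarbenium aldol closure in acetal-initiated 3-acyltetrahydrofuran syntheses. The spiro centre is set by the catalyst, since the phosphate holds the enol O–H by a hydrogen bond and the cation by ion pairing, the chroman C-8–benzofuran C-2 axis turns freely in 20, and the faster of the interconverting diastereomeric ion pairs should react, so both acetal epimers converge while the remote chroman centre has little say. The benzylic centre is set relative to it by the substrate, because the aryl group of the cation takes the side of the bare ring oxygen O-1 and avoids the side of C-3–OH···phosphate and the 4-benzyloxy group, which places the aryl group cis to O-1 as in the target. The step needs C- over O-attack (O-attack only returns 19, C-attack is irreversible) and reaction at C-2 alone (the tether lets no other nucleophilic carbon reach the cation), and the weak acid should leave the chroman and the benzyl ethers untouched.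

Step 14
Reactants: 21 penta-O-benzyldaphnodorin C
Product: 22 daphnodorin C, (2S,2'S,8'S)-4,5',6-trihydroxy-2',8'-bis(4-hydroxyphenyl)-3',4'-dihydro-2'H,8'H-spiro[1-benzofuran-2,9'-furo[2,3-h]chromen]-3-one
Conditions: H2 (1 atm), 10 % Pd/C, THF/MeOH, rt
Reagents that add atoms: none
Why: Catalytic hydrogenolysis of the five primary O-benzyl ethers, which should be cleaved much faster than the two hindered cyclic secondary benzylic C–O bonds, under neutral conditions that touch neither the deactivated aryl ketone nor the three stereocentres.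

## Compound list

1 | 2,4,6-trihydroxybenzaldehyde | O=Cc1c(O)cc(O)cc1O | starting material
2 | 2,6-dihydroxy-4-(methoxymethoxy)benzaldehyde | O=Cc1c(O)cc(OCOC)cc1O | intermediate
3 | 2-(benzyloxy)-6-hydroxy-4-(methoxymethoxy)benzaldehyde | O=Cc1c(O)cc(OCOC)cc1OCc1ccccc1 | intermediate
4 | 1-[4-(benzyloxy)phenyl]ethanone | CC(=O)c1ccc(OCc2ccccc2)cc1 | starting material
5 | (E)-3-[2-(benzyloxy)-6-hydroxy-4-(methoxymethoxy)phenyl]-1-[4-(benzyloxy)phenyl]prop-2-en-1-one | O=C(/C=C/c1c(O)cc(OCOC)cc1OCc1ccccc1)c1ccc(OCc2ccccc2)cc1 | intermediate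
6 | 3-[2-(benzyloxy)-6-hydroxy-4-(methoxymethoxy)phenyl]-1-[4-(benzyloxy)phenyl]propan-1-one (not isolated) | O=C(CCc1c(O)cc(OCOC)cc1OCc1ccccc1)c1ccc(OCc2ccccc2)cc1 | intermediate
7 | (1R)-3-[2-(benzyloxy)-6-hydroxy-4-(methoxymethoxy)phenyl]-1-[4-(benzyloxy)phenyl]propan-1-ol | O[C@@H](c1ccc(OCc2ccccc2)cc1)CCc1c(O)cc(OCOC)cc1OCc1ccccc1 | intermediate
8 | (2S)-5-(benzyloxy)-2-[4-(benzyloxy)phenyl]-7-(methoxymethoxy)chromane | COCOc1cc(OCc2ccccc2)c2c(c1)O[C@H](c1ccc(OCc3ccccc3)cc1)CC2 | intermediate
9 | (2S)-5-(benzyloxy)-2-[4-(benzyloxy)phenyl]-8-bromo-7-(methoxymethoxy)chromane | COCOc1cc(OCc2ccccc2)c2c(c1Br)O[C@H](c1ccc(OCc3ccccc3)cc1)CC2 | intermediate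
10 | 4,6-dihydroxy-1-benzofuran-3(2H)-one | O=C1COc2cc(O)cc(O)c12 | starting material
11 | 4,6-bis(benzyloxy)-1-benzofuran-3(2H)-one | O=C1COc2cc(OCc3ccccc3)cc(OCc3ccccc3)c12 | intermediate
12 | 4,6-bis(benzyloxy)-3-(methoxymethoxy)-1-benzofuran | COCOc1coc2cc(OCc3ccccc3)cc(OCc3ccccc3)c12 | intermediate
13 | [4,6-bis(benzyloxy)-3-(methoxymethoxy)-1-benzofuran-2-yl]lithium (not isolated) | COCOc1c([Li])oc2cc(OCc3ccccc3)cc(OCc3ccccc3)c12 | intermediate
14 | [4,6-bis(benzyloxy)-3-(methoxymethoxy)-1-benzofuran-2-yl]zinc chloride (not isolated) | COCOc1c([Zn]Cl)oc2cc(OCc3ccccc3)cc(OCc3ccccc3)c12 | intermediate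
15 | (2S)-5-(benzyloxy)-2-[4-(benzyloxy)phenyl]-8-[4,6-bis(benzyloxy)-3-(methoxymethoxy)-1-benzofuran-2-yl]-7-(methoxymethoxy)chromane | COCOc1cc(OCc2ccccc2)c2c(c1-c1oc3cc(OCc4ccccc4)cc(OCc4ccccc4)c3c1OCOC)O[C@H](c1ccc(OCc3ccccc3)cc1)CC2 | intermediate
16 | 4,6-bis(benzyloxy)-2-{(2S)-5-(benzyloxy)-2-[4-(benzyloxy)phenyl]-7-hydroxychroman-8-yl}-1-benzofuran-3(2H)-one, both C-2 epimers | O=C1C(c2c(O)cc(OCc3ccccc3)c3c2O[C@H](c2ccc(OCc4ccccc4)cc2)CC3)Oc2cc(OCc3ccccc3)cc(OCc3ccccc3)c12 | intermediate
17 | 4-(benzyloxy)benzaldehyde | O=Cc1ccc(OCc2ccccc2)cc1 | starting material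
18 | 1-(benzyloxy)-4-(dichloromethyl)benzene | ClC(Cl)c1ccc(OCc2ccccc2)cc1 | intermediate
19 | cyclic 4-(benzyloxy)benzylidene acetal (1,3-dioxepine) bridging chroman O-7 and benzofuran O-3, chroman C-2 S, both acetal epimers | C1(c2ccc(OCc3ccccc3)cc2)Oc2cc(OCc3ccccc3)c3c(c2-c2oc4cc(OCc5ccccc5)cc(OCc5ccccc5)c4c2O1)O[C@H](c1ccc(OCc2ccccc2)cc1)CC3 | intermediate
20 | ring-opened oxocarbenium ion: 3-hydroxybenzofuran (enol) carrying the 4-(benzyloxy)benzylidene oxocarbenium unit on chroman O-7, counter-ion the chiral phosphate (not isolated) | Oc1c(-c2c([O+]=Cc3ccc(OCc4ccccc4)cc3)cc(OCc3ccccc3)c3c2O[C@H](c2ccc(OCc4ccccc4)cc2)CC3)oc2cc(OCc3ccccc3)cc(OCc3ccccc3)c12 | intermediate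
21 | penta-O-benzyldaphnodorin C, (2S,2'S,8'S), aryl at C-8' cis to benzofuranone O-1 | O=C1c2c(OCc3ccccc3)cc(OCc3ccccc3)cc2O[C@]12c1c(cc(OCc3ccccc3)c3c1O[C@H](c1ccc(OCc4ccccc4)cc1)CC3)O[C@H]2c1ccc(OCc2ccccc2)cc1 | intermediate
22 | daphnodorin C, (2S,2'S,8'S) | O=C1c2c(O)cc(O)cc2O[C@]12c1c(cc(O)c3c1O[C@H](c1ccc(O)cc1)CC3)O[C@H]2c1ccc(O)cc1 | target

## Step count and risks

Total step count: 14. Longest linear sequence: 11 (steps 1–6, 9, 10, 12, 13, 14).

**1. Step 13 (labelled).** The catalyst may discriminate poorly between the two faces of C-2. Ionisation may also be so slow that hydrolysis and an uncatalysed background closure take over. The fallback uses known chemistry: it gives up catalyst control and uses the chroman stereocentre as an internal resolving handle. It sets out from 19, which is rearranged in the classical Petasis–Ferrier manner with Me2AlCl in CH2Cl2 at −78 → 0 °C. The relative configuration (aryl cis to O-1) should still be fixed by the substrate. This should give 21 together with its (2R,2'S,8'R)-diastereomer F1. The two are diastereomers because of the chroman centre and are separated by chromatography or crystallisation. The route is rejoined at 21.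

**2. Step 12.** The enolate may be alkylated at carbon, with uncontrolled early closure, or the labile dichloride may hydrolyse and oligomerise. The fallback replaces the base-mediated bridging by acid-catalysed transacetalisation telescoped with the rearrangement. It sets out from 17, which with trimethyl orthoformate and catalytic PPTS in MeOH gives 1-(benzyloxy)-4-(dimethoxymethyl)benzene F2. 16 and F2 are then combined with the chiral acid (the enantiomer that delivers 21) and 5 Å MS in toluene. Exchange at the phenol generates 19 and 20 only in the flask, where they are drained by the irreversible C–C closure. The route is rejoined at 21.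

**3. Step 9.** Transmetalation and reductive elimination between the two ortho-crowded partners may be slow, so that protodezincation of the heteroarylzinc takes over. The fallback changes the union from biaryl coupling to enolate arylation. It sets out from 9 and 11. Palladium-catalysed ketone α-arylation (Pd2(dba)3, XPhos, NaOt-Bu, toluene, 80 °C) of the unhindered CH2 enolate should give 4,6-bis(benzyloxy)-2-{(2S)-5-(benzyloxy)-2-[4-(benzyloxy)phenyl]-7-(methoxymethoxy)chroman-8-yl}-1-benzofuran-3(2H)-one F3. The single MOM group of F3 is removed as in step 10. The route is rejoined at 16.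

## Further compounds

F1 | step 13 | (2R,2'S,8'R)-diastereomer of penta-O-benzyldaphnodorin C | O=C1c2c(OCc3ccccc3)cc(OCc3ccccc3)cc2O[C@@]12c1c(cc(OCc3ccccc3)c3c1O[C@H](c1ccc(OCc4ccccc4)cc1)CC3)O[C@@H]2c1ccc(OCc2ccccc2)cc1
F2 | step 12 | 1-(benzyloxy)-4-(dimethoxymethyl)benzene | COC(OC)c1ccc(OCc2ccccc2)cc1
F3 | step 9 | 4,6-bis(benzyloxy)-2-{(2S)-5-(benzyloxy)-2-[4-(benzyloxy)phenyl]-7-(methoxymethoxy)chroman-8-yl}-1-benzofuran-3(2H)-one, both C-2 epimers | O=C1C(c2c(OCOC)cc(OCc3ccccc3)c3c2O[C@H](c2ccc(OCc4ccccc4)cc2)CC3)Oc2cc(OCc3ccccc3)cc(OCc3ccccc3)c12
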